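**Plan**

- Cuts (labdane numbering): the butenolide at C12–C13 and its ring (Morita–Baylis–Hillman reaction, ring-closing metathesis); C8=C17 and C9–C11 (Wittig reaction, enolate alkylation); then ring A at C1–C2 and C4–C5, which leaves a ring B cyclohexenol and methyl but-2-ynoate as the C2–C3–C4–C19 piece.
- Forward: ring B by a catalytic asymmetric Diels–Alder reaction; ring A in one pot by Claisen rearrangement (C4–C5) and dianion cycloalkylation (C1–C2); then C4 methylation, reduction, C8/C9 functionalisation, side chain, butenolide last.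
- Enabling feature: ring A (C1–C2–C3–C4–C5–C10) carries its oxygen at C3, so C2 and C4 are the two α-carbons of an acetoacetate; C5 is the allylic terminus of a C7 carbinol in ring B; C1 sits on the quaternary C10 as a neopentyl electrophile.
- Stereochemistry: C10 from the Diels–Alder catalyst; C7 from a catalyst-controlled reduction, relayed to C5 by the suprafacial [3,3] shift (trans ring fusion); C4 by alkylation anti to the C10 methyl; C3 by hydride; C9 by equilibration; C12 by the chiral amine catalyst.

Key step: step 6

Remark: positions are named by labdane numbering (C1–C20), and the target is taken as the 12R epimer that the SMILES encodes.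

**Step 1**
Reactants: 1 methacrolein; 2 (E)-3-(tert-butyldimethylsilyloxy)-N,N-dimethylbuta-1,3-dien-1-amine
Product: 3 (1S,2R)-4-(tert-butyldimethylsilyloxy)-2-(dimethylamino)-1-methylcyclohex-3-ene-1-carbaldehyde
Conditions: (salen)CrSbF6 (trivalent chromium; salen = N,N′-bis(3,5-di-tert-butylsalicylidene)cyclohexane-1,2-diamine dianion; 5 mol %; the enantiomer that gives the 1S adduct), 4 Å MS, CH2Cl2, −40 °C
Reagents that add atoms: none
Why: Catalytic enantioselective Diels–Alder reaction of a 1-amino-3-siloxydiene with an α-substituted acrolein, in which the chiral Lewis acid bound to the aldehyde fixes the quaternary carbon (later C10) and endo addition places CHO cis to NMe2.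

**Step 2**
Reactants: 3 (1S,2R)-4-(tert-butyldimethylsilyloxy)-2-(dimethylamino)-1-methylcyclohex-3-ene-1-carbaldehyde
Product: 5 (S)-4-(hydroxymethyl)-4-methylcyclohex-2-en-1-one, via amino alcohol 4 (not isolated)
Conditions: LiAlH4, Et2O, −78 → 0 °C; then aq. HF, MeCN, rt
Reagents that add atoms: none
Why: Hydride reduction of the aldehyde, then acid-mediated cleavage of the silyl enol ether and β-elimination of dimethylamine, should unmask the enone without touching the quaternary centre.

**Step 3**
Reactants: 5 (S)-4-(hydroxymethyl)-4-methylcyclohex-2-en-1-one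
Product: 6 [(1S)-1-methyl-4-oxocyclohex-2-en-1-yl]methyl 4-methylbenzenesulfonate
Conditions: TsCl, pyridine, DMAP (cat.), CH2Cl2, 0 °C → rt
Reagents that add atoms: p-toluenesulfonyl chloride, Cc1ccc(cc1)S(Cl)(=O)=O
Why: Sulfonylation of the primary alcohol turns C1 into a latent electrophile that, being neopentyl and without β-hydrogen, can neither eliminate nor be displaced before step 6.

**Step 4**
Reactants: 6 [(1S)-1-methyl-4-oxocyclohex-2-en-1-yl]methyl 4-methylbenzenesulfonate
Product: 7 [(1S,4S)-4-hydroxy-1-methylcyclohex-2-en-1-yl]methyl 4-methylbenzenesulfonate (OH cis to the ring methyl)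
Conditions: (R)-2-methyl-CBS-oxazaborolidine (20 mol %), BH3·SMe2, THF, −30 °C
Reagents that add atoms: none
Why: Corey–Bakshi–Shibata 1,2-reduction of the enone under catalyst control (alkenyl arm as the large group) should set the C7 carbinol cis to the C10 methyl group.

**Step 5**
Reactants: 7 [(1S,4S)-4-hydroxy-1-methylcyclohex-2-en-1-yl]methyl 4-methylbenzenesulfonate; 8 methyl but-2-ynoate
Product: 9 methyl (E)-3-{[(1S,4S)-4-methyl-4-(tosyloxymethyl)cyclohex-2-en-1-yl]oxy}but-2-enoate
Conditions: PMe3 (20 mol %), CH2Cl2, 0 °C → rt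
Reagents that add atoms: none
Why: Trialkylphosphine-catalysed oxa-Michael addition of the alcohol to the ynoate should give the (E)-β-alkoxycrotonate, which is the O-allyl enol ether of methyl acetoacetate, with the C7 configuration untouched.

**Step 6**
Reactants: 9 methyl (E)-3-{[(1S,4S)-4-methyl-4-(tosyloxymethyl)cyclohex-2-en-1-yl]oxy}but-2-enoate
Product: 11 methyl (4aR,8aR)-4a-methyl-2-oxo-1,2,3,4,4a,5,6,8a-octahydronaphthalene-1-carboxylate (trans-fused; C4 epimers and enol), via Claisen keto ester 10 (not isolated)
Conditions: PhMe, 180 °C (sealed tube); cool; then LiN(i-Pr)2 (2.3 equiv), THF, −78 °C → rt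
Reagents that add atoms: none
Why: Heating makes the allyl vinyl ether of 9 undergo a concerted suprafacial [3,3] Claisen rearrangement in which the C7–O bond breaks as C4–C5 forms to give the C-allylated acetoacetate 10, and two equivalents of LiN(i-Pr)2 then generate the α,γ-dianion whose γ-carbon (C2) displaces the tosylate at C1. The closest known reaction types are the thermal rearrangement of O-allyl acetoacetate enol ethers (the original Claisen rearrangement) and the γ-alkylation of β-keto ester dianions. Ring A (C1–C2–C3–C4–C5–C10) closes by a 6-(enolendo)-exo-tet carbon alkylation. C5 is set by 1,3-chirality transfer, since the new bond must form on the face from which the C7 oxygen departs, which is the face of the C10 methyl group, so that H5 ends anti to that methyl; C4 stays enolisable and is fixed in step 7. The step needs C-alkylation at C2 in preference to O-alkylation, which complete dianion formation at −78 °C before warming should secure, and it needs the tosylate to survive 180 °C and strong base, which its neopentyl position without β-hydrogen should secure. The trans ring fusion follows because C4 on C5 and C1 on C10 are trans and can both be equatorial on ring B.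

**Step 7**
Reactants: 11 methyl (4aR,8aR)-4a-methyl-2-oxo-1,2,3,4,4a,5,6,8a-octahydronaphthalene-1-carboxylate
Product: 12 methyl (1S,4aR,8aS)-1,4a-dimethyl-2-oxo-1,2,3,4,4a,5,6,8a-octahydronaphthalene-1-carboxylate
Conditions: K2CO3, MeI, acetone, 40 °C
Reagents that add atoms: iodomethane, CI
Why: C-alkylation of the β-keto ester enolate, in which methyl iodide should approach C4 from the face away from the axial C10 methyl group so that the ester ends up axial and cis to it.

**Step 8**
Reactants: 12 methyl (1S,4aR,8aS)-1,4a-dimethyl-2-oxo-1,2,3,4,4a,5,6,8a-octahydronaphthalene-1-carboxylate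
Product: 13 (1R,2R,4aR,8aS)-1-(hydroxymethyl)-1,4a-dimethyl-1,2,3,4,4a,5,6,8a-octahydronaphthalen-2-ol
Conditions: LiAlH4, THF, 0 °C → rt
Reagents that add atoms: none
Why: Hydride reduction of ketone and ester, in which axial delivery to C3 from the face remote from the two axial groups at C4 and C10 should give the equatorial C3 alcohol.

**Step 9**
Reactants: 13 (1R,2R,4aR,8aS)-1-(hydroxymethyl)-1,4a-dimethyl-1,2,3,4,4a,5,6,8a-octahydronaphthalen-2-ol
Product: 14 3,19-O-isopropylidene derivative of 13 (1,3-dioxane across C3–O and C19–O; ring B alkene C6=C7)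
Conditions: 2,2-dimethoxypropane, PPTS (cat.), CH2Cl2, rt
Reagents that add atoms: 2,2-dimethoxypropane, COC(C)(C)OC
Why: Acid-catalysed transketalisation closes an unstrained six-membered acetonide over the 1,3-diol, which this equatorial OH and axial CH2OH pair forms readily.

**Step 10**
Reactants: 14 3,19-O-isopropylidene derivative of 13
Product: 15 acetonide enone with the C8 ketone conjugated to C6=C7
Conditions: Rh2(cap)4 (1 mol %; cap = caprolactamate), t-BuOOH, K2CO3, CH2Cl2, rt
Reagents that add atoms: tert-butyl hydroperoxide, CC(C)(C)OO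
Why: Catalytic allylic C–H oxidation by tert-butylperoxyl radicals, in which the secondary C8–H should be abstracted in preference to the buried tertiary C5–H and oxygen should enter at the less hindered C8 terminus.

**Step 11**
Reactants: 15 acetonide enone with the C8 ketone conjugated to C6=C7; 16 methyl bromoacetate
Product: 17 enone 15 carrying CH2CO2Me at C9 (mixture of C9 epimers)
Conditions: LiN(i-Pr)2, THF, −78 °C; then 16, DMPU, −78 → −20 °C
Reagents that add atoms: none
Why: Kinetic α′-deprotonation of the enone (only C9 carries α′-hydrogens) and SN2 alkylation with the reactive α-bromo ester should install C11–C12, the C9 configuration being corrected in step 12.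

**Step 12**
Reactants: 17 enone 15 carrying CH2CO2Me at C9
Product: 19 saturated 8-keto methyl ester with the C9 side chain equatorial (H9 anti to the C10 methyl), via keto ester epimers 18 (not isolated)
Conditions: H2 (1 atm), Pd/C, EtOAc, rt; then NaOMe (cat.), MeOH, rt
Reagents that add atoms: none
Why: Heterogeneous hydrogenation of the conjugated C6=C7 bond, then base equilibration through the C8 enolate, should place the C9 side chain in the equatorial position found in this natural product family.

**Step 13**
Reactants: 19 saturated 8-keto methyl ester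
Product: 20 8(17)-methylidene methyl ester
Conditions: Ph3PCH3Br, KOt-Bu, THF, 0 → 50 °C
Reagents that add atoms: methyltriphenylphosphonium bromide, C[P+](c1ccccc1)(c1ccccc1)c1ccccc1.[Br-]
Why: Wittig methylenation of the hindered ketone should give the exocyclic alkene, and enolisation by the basic ylide does no harm because C9 is already in its thermodynamic configuration.

**Step 14**
Reactants: 20 8(17)-methylidene methyl ester
Product: 21 8(17)-methylidene aldehyde (C12 aldehyde)
Conditions: i-Bu2AlH, CH2Cl2, −78 °C
Reagents that add atoms: none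
Why: Partial reduction of the unhindered methyl ester at low temperature stops at the tetrahedral aluminium hemiacetal, which releases the aldehyde on work-up.

**Step 15**
Reactants: 21 8(17)-methylidene aldehyde; 22 1,1,1,3,3,3-hexafluoropropan-2-yl acrylate; 23 allyl alcohol
Product: 25 (12R) allyl 2-methylidene-3-hydroxy ester, via hexafluoroisopropyl ester 24 (not isolated)
Conditions: β-isocupreidine (10 mol %), DMF, −55 °C; then 23, Et3N, rt
Reagents that add atoms: none
Why: Morita–Baylis–Hillman reaction of the activated acrylate under chiral amine catalysis, expected to give the 12R carbinol by catalyst control as with other aliphatic aldehydes (the quinine-derived pseudo-enantiomeric catalyst would give the epimer), followed by acyl transfer of the activated ester to allyl alcohol.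

**Step 16**
Reactants: 25 (12R) allyl 2-methylidene-3-hydroxy ester
Product: 26 3,19-O-isopropylidene derivative of the target
Conditions: second-generation Grubbs catalyst (5 mol %), CH2Cl2, 40 °C
Reagents that add atoms: none
Why: Ring-closing metathesis between the allyl and acrylate alkenes should form the five-membered butenolide with loss of ethylene, while the hindered exocyclic methylene could only give a strained or large ring and should stay out.

**Step 17**
Reactants: 26 3,19-O-isopropylidene derivative of the target
Product: 27 (12R)-14-deoxy-12-hydroxyandrographolide (CNP0270153.1)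
Conditions: AcOH/H2O (7:3), rt
Reagents that add atoms: none
Why: Mild acid hydrolysis of the acetonide, a deprotection that the butenolide, the C12 carbinol and the exocyclic alkene of this family should tolerate.

**Compound list**

1 | methacrolein | C=C(C)C=O | starting material
2 | (E)-3-(tert-butyldimethylsilyloxy)-N,N-dimethylbuta-1,3-dien-1-amine | CN(C)/C=C/C(=C)O[Si](C)(C)C(C)(C)C | starting material
3 | (1S,2R)-4-(tert-butyldimethylsilyloxy)-2-(dimethylamino)-1-methylcyclohex-3-ene-1-carbaldehyde | O=C[C@@]1(C)CCC(O[Si](C)(C)C(C)(C)C)=C[C@H]1N(C)C | intermediate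
4 | [(1S,2R)-4-(tert-butyldimethylsilyloxy)-2-(dimethylamino)-1-methylcyclohex-3-en-1-yl]methanol | OC[C@@]1(C)CCC(O[Si](C)(C)C(C)(C)C)=C[C@H]1N(C)C | intermediate
5 | (S)-4-(hydroxymethyl)-4-methylcyclohex-2-en-1-one | O=C1C=C[C@@](C)(CO)CC1 | intermediate
6 | [(1S)-1-methyl-4-oxocyclohex-2-en-1-yl]methyl 4-methylbenzenesulfonate | O=C1C=C[C@@](C)(COS(=O)(=O)c2ccc(C)cc2)CC1 | intermediate
7 | [(1S,4S)-4-hydroxy-1-methylcyclohex-2-en-1-yl]methyl 4-methylbenzenesulfonate | O[C@@H]1C=C[C@@](C)(COS(=O)(=O)c2ccc(C)cc2)CC1 | intermediate
8 | methyl but-2-ynoate | CC#CC(=O)OC | starting material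
9 | methyl (E)-3-{[(1S,4S)-4-methyl-4-(tosyloxymethyl)cyclohex-2-en-1-yl]oxy}but-2-enoate | COC(=O)/C=C(\C)O[C@@H]1C=C[C@@](C)(COS(=O)(=O)c2ccc(C)cc2)CC1 | intermediate
10 | methyl 2-[(1R,6S)-6-methyl-6-(tosyloxymethyl)cyclohex-2-en-1-yl]-3-oxobutanoate (C4 unassigned) | COC(=O)C(C(C)=O)[C@H]1C=CCC[C@]1(C)COS(=O)(=O)c1ccc(C)cc1 | intermediate
11 | methyl (4aR,8aR)-4a-methyl-2-oxo-1,2,3,4,4a,5,6,8a-octahydronaphthalene-1-carboxylate (C4 unassigned) | COC(=O)C1C(=O)CC[C@@]2(C)CCC=C[C@H]12 | intermediate
12 | methyl (1S,4aR,8aS)-1,4a-dimethyl-2-oxo-1,2,3,4,4a,5,6,8a-octahydronaphthalene-1-carboxylate | COC(=O)[C@]1(C)C(=O)CC[C@@]2(C)CCC=C[C@H]12 | intermediate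
13 | (1R,2R,4aR,8aS)-1-(hydroxymethyl)-1,4a-dimethyl-1,2,3,4,4a,5,6,8a-octahydronaphthalen-2-ol | OC[C@]1(C)[C@H](O)CC[C@@]2(C)CCC=C[C@H]12 | intermediate
14 | 3,19-O-isopropylidene derivative of 13 | CC1(C)OC[C@]2(C)[C@H](O1)CC[C@@]3(C)CCC=C[C@H]23 | intermediate
15 | acetonide enone (C8 ketone, C6=C7) | CC1(C)OC[C@]2(C)[C@H](O1)CC[C@@]3(C)CC(=O)C=C[C@H]23 | intermediate
16 | methyl bromoacetate | COC(=O)CBr | starting material
17 | enone 15 with CH2CO2Me at C9 (C9 epimers) | CC1(C)OC[C@]2(C)[C@H](O1)CC[C@@]3(C)C(CC(=O)OC)C(=O)C=C[C@H]23 | intermediate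
18 | saturated 8-keto methyl ester (C9 epimers) | CC1(C)OC[C@]2(C)[C@H](O1)CC[C@@]3(C)C(CC(=O)OC)C(=O)CC[C@H]23 | intermediate
19 | saturated 8-keto methyl ester, C9 side chain equatorial | CC1(C)OC[C@]2(C)[C@H](O1)CC[C@@]3(C)[C@H](CC(=O)OC)C(=O)CC[C@H]23 | intermediate
20 | 8(17)-methylidene methyl ester | CC1(C)OC[C@]2(C)[C@H](O1)CC[C@@]3(C)[C@H](CC(=O)OC)C(=C)CC[C@H]23 | intermediate
21 | 8(17)-methylidene aldehyde | CC1(C)OC[C@]2(C)[C@H](O1)CC[C@@]3(C)[C@H](CC=O)C(=C)CC[C@H]23 | intermediate
22 | 1,1,1,3,3,3-hexafluoropropan-2-yl acrylate | C=CC(=O)OC(C(F)(F)F)C(F)(F)F | starting material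
23 | allyl alcohol | C=CCO | starting material
24 | (12R) Morita–Baylis–Hillman adduct, hexafluoroisopropyl ester | C=C1CC[C@@H]2[C@]3(C)COC(C)(C)O[C@@H]3CC[C@@]2(C)[C@@H]1C[C@@H](O)C(=C)C(=O)OC(C(F)(F)F)C(F)(F)F | intermediate
25 | (12R) allyl 2-methylidene-3-hydroxy ester | C=C1CC[C@@H]2[C@]3(C)COC(C)(C)O[C@@H]3CC[C@@]2(C)[C@@H]1C[C@@H](O)C(=C)C(=O)OCC=C | intermediate
26 | 3,19-O-isopropylidene derivative of the target | C=C1CC[C@@H]2[C@]3(C)COC(C)(C)O[C@@H]3CC[C@@]2(C)[C@@H]1C[C@@H](O)C1=CCOC1=O | intermediate
27 | 3-{(1R)-1-hydroxy-2-[(1R,4aS,5R,6R,8aS)-6-hydroxy-5-(hydroxymethyl)-5,8a-dimethyl-2-methylidenedecahydronaphthalen-1-yl]ethyl}furan-2(5H)-one | C=C1CC[C@@H]2[C@](C)(CO)[C@H](O)CC[C@@]2(C)[C@@H]1C[C@@H](O)C1=CCOC1=O | target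

**Totals**

Total step count: 17. Longest linear sequence: 17 steps (from 1 and 2 to 27).

**Steps most likely to fail**

Step 6. The [3,3] shift has to form a bond at C5 next to the quaternary C10, so at 180 °C it may be slow enough for thermal elimination of the allylic ether to compete. In the closure, the displacement at the neopentyl carbon may be slow enough for O-alkylation or intermolecular reaction to take over. The fallback sets out from 7 and returns at 11. Compound 7 is acylated with 2,2,6-trimethyl-4H-1,3-dioxin-4-one (PhMe, 110 °C) to (1S,4S)-4-methyl-4-(tosyloxymethyl)cyclohex-2-en-1-yl 3-oxobutanoate F1. Its ester dianion (LiN(i-Pr)2, 2.2 equiv, THF, −78 → 65 °C) undergoes the Carroll rearrangement, which forms the C4–C5 bond at far lower temperature, to give the β-keto acid F2. Cold esterification with Me3SiCHN2 gives 10 as an isolated compound. The ring closure is then run on its own with NaH followed by n-BuLi (THF, 0 °C → rt) to reach 11.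

Step 10. Regiocontrol may be poor: hydrogen abstraction at C5, or oxygen delivery at C6 through the delocalised allyl radical, would give transposed enones, and over-oxidation is possible. The fallback sets out from 14 and returns at 15. SeO2 (cat.) with t-BuOOH in CH2Cl2 hydroxylates the allylic methylene by an ene reaction followed by a [2,3] shift, which returns the double bond to C6=C7 and gives the C8 allylic alcohol F3. Dess–Martin periodinane then oxidises it to 15.

Step 15. Conversion of the hindered, enolisable aldehyde in the amine-catalysed addition may be low, self-condensation or dioxanone formation may compete, and catalyst control at C12 may be incomplete. The fallback sets out from 21 and returns at 26. The lithium enolate of 3-(phenylselanyl)oxolan-2-one (LiN(i-Pr)2, THF, −78 °C) adds to 21 to give the selenide aldol adduct F4. H2O2 with pyridine brings about selenoxide syn-elimination into the lactone ring to give the butenolide carbinol as a C12 epimer mixture F5. Dess–Martin periodinane gives the 12-ketone F6. Reduction with (S)-2-methyl-CBS-oxazaborolidine and catecholborane (butenolide alkenyl carbon as the large group) then sets 12R and gives 26.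

**Further compounds**

F1 | step 6 | (1S,4S)-4-methyl-4-(tosyloxymethyl)cyclohex-2-en-1-yl 3-oxobutanoate | CC(=O)CC(=O)O[C@@H]1C=C[C@@](C)(COS(=O)(=O)c2ccc(C)cc2)CC1
F2 | step 6 | 2-[(1R,6S)-6-methyl-6-(tosyloxymethyl)cyclohex-2-en-1-yl]-3-oxobutanoic acid | CC(=O)C(C(O)=O)[C@H]1C=CCC[C@]1(C)COS(=O)(=O)c1ccc(C)cc1
F3 | step 10 | acetonide C8 allylic alcohol (C6=C7 retained; C8 epimers) | CC1(C)OC[C@]2(C)[C@H](O1)CC[C@@]3(C)CC(O)C=C[C@H]23
F4 | step 15 | selenide aldol adduct (C12 and C13 epimers) | C=C1CC[C@@H]2[C@]3(C)COC(C)(C)O[C@@H]3CC[C@@]2(C)[C@@H]1CC(O)C1([Se]c2ccccc2)CCOC1=O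
F5 | step 15 | butenolide carbinol acetonide (C12 epimers) | C=C1CC[C@@H]2[C@]3(C)COC(C)(C)O[C@@H]3CC[C@@]2(C)[C@@H]1CC(O)C1=CCOC1=O
F6 | step 15 | 12-oxo butenolide acetonide | C=C1CC[C@@H]2[C@]3(C)COC(C)(C)O[C@@H]3CC[C@@]2(C)[C@@H]1CC(=O)C1=CCOC1=O
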